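**Strategy.** The target, a guai-4-en-3-one, is disconnected to a eudesmane. Its cyclopentenone (C1–C5) is the contracted A ring of a cross-conjugated eudesma-1,4-dien-3-one, and its cycloheptane (C1, C5–C10) is the expanded B ring. The feature used is that C10, the methyl-bearing carbon next to the ring-fusion carbon C1, was the angular carbon of a decalin. One photochemical step (santonin-type rearrangement in aqueous acetic acid) forms C1–C5, cleaves C5–C10, creates the 4-methylcyclopentenone and leaves C10 as a carbinol that is later reduced. The precursor is a 10β-methyl dienone already carrying the 8β-propanoate and the 11-acetate, assembled by an auxiliary-controlled Robinson annulation, an acetone aldol and a ketone reduction. C1 is equilibrated last.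

Key step: step 8

Remark: 1 is taken as a catalogue compound (racemic); its stereocentre is erased in the enamine tautomer of 5, so no resolution is needed.

Step 1
Reactants: 1 7-methyl-1,4-dioxaspiro[4.5]decan-8-one; 2 (R)-1-phenylethylamine; 3 pent-1-en-3-one; 4 water
Product: 7 (7R)-7-methyl-7-(3-oxopentyl)-1,4-dioxaspiro[4.5]decan-8-one, via imine 5 (not isolated), via alkylated imine 6 (not isolated)
Conditions: 2, toluene, reflux, Dean–Stark; then 3, THF, 40 °C; then 20% aq. AcOH, rt
Reagents that add atoms: pent-1-en-3-one (3), CCC(=O)C=C; water (4), O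
Why: Deracemising Michael addition of a chiral imine (d'Angelo variant of the Robinson annulation): the more substituted secondary enamine tautomer of 5 adds to 3 through a compact aza-ene-like transition state on the face anti to the phenyl group of the (R)-auxiliary, which sets the quaternary centre as R (the later 10β-methyl), and dilute acetic acid hydrolyses the imine without touching the dioxolane.

Step 2
Reactants: 7 (7R)-7-methyl-7-(3-oxopentyl)-1,4-dioxaspiro[4.5]decan-8-one
Product: 9 (4aR)-6,6-(ethane-1,2-diyldioxy)-1,4a-dimethyl-4,4a,5,6,7,8-hexahydronaphthalen-2(3H)-one, via ketol 8 (not isolated)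
Conditions: NaOMe (0.5 equiv), MeOH, 60 °C
Reagents that add atoms: none
Why: Base-mediated intramolecular aldol condensation completes the Robinson annulation; the dioxolane is inert to methoxide and the quaternary centre is not enolisable.

Step 3
Reactants: 9 enone ketal; 4 water
Product: 11 (4aS)-1,4a-dimethyl-4a,5,7,8-tetrahydronaphthalene-2,6-dione, via dienone ketal 10 (not isolated)
Conditions: DDQ (1.3 equiv), dioxane, reflux; then 1 M HCl, THF, rt
Reagents that add atoms: water (4), O
Why: DDQ dehydrogenation of the Δ4-3-ketone through its Δ2,4-dienol introduces the 1,2-double bond (steroid-type 1,4-dien-3-one formation), dilute acid then hydrolyses the dioxolane, and the dienone thereby loses its α′-protons ahead of the enolate chemistry.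

Step 4
Reactants: 11 dienedione; 12 acetone
Product: 13 (7R,10S)-11-hydroxyeudesma-1,4-diene-3,8-dione (7β side chain, 10β-methyl)
Conditions: LDA (1.1 equiv), THF, −78 °C; ZnCl2 (1.1 equiv); 12, −78 → −20 °C; aq. NH4Cl
Reagents that add atoms: acetone (12), CC(C)=O
Why: Directed aldol addition of a preformed enolate: LDA deprotonates the only kinetically accessible α-position, C7 (C9 is neopentyl, the dienone has no α′-H), and the zinc aldolate, which forms reversibly, settles on the chelate with the bulky 2-hydroxyprop-2-yl group equatorial, that is 7β and cis to the axial angular methyl in the flat formula.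

Step 5
Reactants: 13 aldol adduct
Product: 14 (7S,8R,10S)-8,11-dihydroxyeudesma-1,4-dien-3-one (8β-OH, 7β side chain, 10β-methyl)
Conditions: NaBH4, MeOH–CH2Cl2, −40 → −20 °C
Reagents that add atoms: none
Why: Borohydride reduces the saturated ketone much faster than the cross-conjugated dienone at low temperature (steroid 17-ketone versus 1,4-dien-3-one precedent), and because the axial trajectory on the β-face is blocked by the syn-axial 10β-methyl group the hydride arrives from the α-face and gives the axial 8β-alcohol cis to the side chain.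

Step 6
Reactants: 14 diol; 15 propanoic anhydride
Product: 16 (7S,8R,10S)-11-hydroxy-8-propanoyloxyeudesma-1,4-dien-3-one
Conditions: 15 (1.5 equiv), Et3N, DMAP (0.1 equiv), CH2Cl2, 0 °C → rt
Reagents that add atoms: propanoic anhydride (15), CCC(=O)OC(=O)CC
Why: DMAP-catalysed acylation esterifies the secondary alcohol and leaves the far more hindered tertiary alcohol free.

Step 7
Reactants: 16 hydroxy propanoate; 17 acetic anhydride
Product: 18 (7S,8R,10S)-11-acetoxy-8-propanoyloxyeudesma-1,4-dien-3-one
Conditions: 17 (5 equiv), DMAP (1.5 equiv), Et3N, CH2Cl2, 40 °C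
Reagents that add atoms: acetic anhydride (17), CC(=O)OC(C)=O
Why: Steglich-type acetylation of the tertiary alcohol with excess anhydride and stoichiometric DMAP under basic conditions, which avoid ionisation at C11 and acyl scrambling.

Step 8
Reactants: 18 diester dienone; 4 water
Product: 19 (1R,7S,8R,10R)-11-acetoxy-10-hydroxy-8-propanoyloxyguai-4-en-3-one (1α-H, 10α-OH, 10β-CH3)
Conditions: hν (medium-pressure Hg lamp, Pyrex), AcOH–H2O (1:1), 15 °C, argon
Reagents that add atoms: water (4), O
Why: Santonin-type photorearrangement of a cross-conjugated cyclohexadienone: excitation of the dienone leads to C1–C5 bonding and a bicyclo[3.1.0]hexenone zwitterion (cyclopropane C1–C5–C10), which is protonated on oxygen in the acidic medium and opened by water at C10 with cleavage of the C5–C10 bond. The closest known reaction is the conversion of α-santonin into isophotosantonic lactone and of 4-methyl-1,4-dien-3-ones of the 1,2-dehydrocyperone type into 10-hydroxyguai-4-en-3-ones in aqueous acetic acid. The six-membered ring A contracts to the cyclopentenone C1–C5 by this 1,5-bonding (a formal 1,2-shift of C5 from C10 to C1), and ring B grows to the seven-membered ring in the same event, so no separate cyclisation is involved. C1 is set stereospecifically by the angular carbon (the bridging C10 must tip to the face of its methyl group, so 10β-methyl gives 1α-H) and C10 takes up water anti to the departing C5 (10α-OH, 10β-CH3); C7 and C8 are not touched. The step needs the 5/7 pathway to win over lumiketone and spiro[4.5]decenone formation, which the C4 methyl group and the protic acidic medium secure, and it needs the esters to survive, which holds in aqueous acetic acid at ambient temperature.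

Step 9
Reactants: 19 hydroxy ketone
Product: 20 (1S,7S,8R)-11-acetoxy-8-propanoyloxyguaia-4,10(14)-dien-3-one (1α-H)
Conditions: SOCl2 (1.5 equiv), pyridine, −20 → 0 °C
Reagents that add atoms: none
Why: Pyridine-mediated anti elimination of the tertiary chlorosulfite (classical dehydration of tertiary carbinols): H-1 is cis to the leaving group and cannot be removed, so the olefin forms away from C1, towards the C14 methyl group, and the C1 configuration is kept.

Step 10
Reactants: 20 exocyclic olefin
Product: 21 (1S,7S,8R,10S)-11-acetoxy-8-propanoyloxyguai-4-en-3-one (1α-H, 10α-H, 10β-CH3)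
Conditions: H2 (1 atm), 5% Pt/C, EtOAc, rt
Reagents that add atoms: none
Why: Heterogeneous hydrogenation saturates the 1,1-disubstituted olefin and not the tetrasubstituted enone; hydrogen is delivered to the equatorial α-face of C10, the β-face being screened by the syn-axial 8β-ester and the 7β side chain, which sets 10α-H and 10β-CH3.

Step 11
Reactants: 21 C1 epimer of the target
Product: 22 (1R,7S,8R,10S)-11-acetoxy-8-propanoyloxyguai-4-en-3-one (1β-H; target, CNP0288556.1)
Conditions: DBU (0.3 equiv), toluene, 50 °C
Reagents that add atoms: none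
Why: Base-mediated γ-epimerisation through the extended dienolate O–C3=C4–C5=C1 under thermodynamic control: only the 1β-H epimer allows a twist-chair cycloheptane with C2, the C10 methyl and the C7 side chain all equatorial, while 21 must hold the methyl group or the side chain axial, and the esters tolerate the non-nucleophilic amidine.

**Compound list**

1 | 7-methyl-1,4-dioxaspiro[4.5]decan-8-one (racemic) | CC1CC2(CCC1=O)OCCO2 | starting material
2 | (R)-1-phenylethylamine | C[C@@H](N)c1ccccc1 | starting material
3 | pent-1-en-3-one (ethyl vinyl ketone) | CCC(=O)C=C | starting material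
4 | water | O | starting material
5 | (R)-N-(7-methyl-1,4-dioxaspiro[4.5]decan-8-ylidene)-1-phenylethanamine | C[C@@H](N=C1CCC2(CC1C)OCCO2)c1ccccc1 | intermediate
6 | (R)-N-[(7R)-7-methyl-7-(3-oxopentyl)-1,4-dioxaspiro[4.5]decan-8-ylidene]-1-phenylethanamine | CCC(=O)CC[C@]1(C)CC2(OCCO2)CCC1=N[C@H](C)c1ccccc1 | intermediate
7 | (7R)-7-methyl-7-(3-oxopentyl)-1,4-dioxaspiro[4.5]decan-8-one | CCC(=O)CC[C@]1(C)CC2(OCCO2)CCC1=O | intermediate
8 | (4aR)-6,6-(ethane-1,2-diyldioxy)-8a-hydroxy-1,4a-dimethyloctahydronaphthalen-2(1H)-one (ketol; carbinol and α-methyl centres unassigned) | CC1C(=O)CC[C@]2(C)CC3(OCCO3)CCC12O | intermediate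
9 | (4aR)-6,6-(ethane-1,2-diyldioxy)-1,4a-dimethyl-4,4a,5,6,7,8-hexahydronaphthalen-2(3H)-one | CC1=C2CCC3(OCCO3)C[C@@]2(C)CCC1=O | intermediate
10 | (4aS)-6,6-(ethane-1,2-diyldioxy)-1,4a-dimethyl-5,6,7,8-tetrahydronaphthalen-2(4aH)-one | CC1=C2CCC3(OCCO3)C[C@@]2(C)C=CC1=O | intermediate
11 | (4aS)-1,4a-dimethyl-4a,5,7,8-tetrahydronaphthalene-2,6-dione | CC1=C2CCC(=O)C[C@@]2(C)C=CC1=O | intermediate
12 | acetone | CC(C)=O | starting material
13 | (7R,10S)-11-hydroxyeudesma-1,4-diene-3,8-dione (7α-H, 10β-CH3) | CC1=C2C[C@H](C(C)(C)O)C(=O)C[C@@]2(C)C=CC1=O | intermediate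
14 | (7S,8R,10S)-8,11-dihydroxyeudesma-1,4-dien-3-one (7α-H, 8β-OH, 10β-CH3) | CC1=C2C[C@H](C(C)(C)O)[C@H](O)C[C@@]2(C)C=CC1=O | intermediate
15 | propanoic anhydride | CCC(=O)OC(=O)CC | starting material
16 | (7S,8R,10S)-11-hydroxy-8-propanoyloxyeudesma-1,4-dien-3-one | CC1=C2C[C@H](C(C)(C)O)[C@H](OC(=O)CC)C[C@@]2(C)C=CC1=O | intermediate
17 | acetic anhydride | CC(=O)OC(C)=O | starting material
18 | (7S,8R,10S)-11-acetoxy-8-propanoyloxyeudesma-1,4-dien-3-one | CC1=C2C[C@H](C(C)(C)OC(C)=O)[C@H](OC(=O)CC)C[C@@]2(C)C=CC1=O | intermediate
19 | (1R,7S,8R,10R)-11-acetoxy-10-hydroxy-8-propanoyloxyguai-4-en-3-one (1α-H, 10α-OH) | CCC(=O)O[C@@H]1C[C@@](C)(O)[C@@H]2CC(=O)C(C)=C2C[C@@H]1C(C)(C)OC(C)=O | intermediate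
20 | (1S,7S,8R)-11-acetoxy-8-propanoyloxyguaia-4,10(14)-dien-3-one (1α-H) | CCC(=O)O[C@@H]1CC(=C)[C@@H]2CC(=O)C(C)=C2C[C@@H]1C(C)(C)OC(C)=O | intermediate
21 | (1S,7S,8R,10S)-11-acetoxy-8-propanoyloxyguai-4-en-3-one (1α-H, 10α-H) | CCC(=O)O[C@@H]1C[C@H](C)[C@@H]2CC(=O)C(C)=C2C[C@@H]1C(C)(C)OC(C)=O | intermediate
22 | (1R,7S,8R,10S)-11-acetoxy-8-propanoyloxyguai-4-en-3-one (1β-H, 10α-H) | CCC(=O)O[C@@H]1C[C@H](C)[C@H]2CC(=O)C(C)=C2C[C@@H]1C(C)(C)OC(C)=O | target

**Step count.** 11 steps in total; the longest linear sequence is 11 steps (fully linear).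

**Steps most likely to fail**

1. Step 4, the aldol addition. The kinetic C7 enolate may pass its charge to the vinylogous C6 position by proton transfer, the aldolate may lose acetone again on warming, and equilibration at C7 may stay incomplete.

2. Step 11, the C1 equilibration. γ-Deprotonation with the mild amidine may be too slow to reach equilibrium, and a stronger alkoxide base would attack the two esters. The fallback sets out from 21: sodium methoxide in methanol (50 °C) removes both acyl groups and at the same time equilibrates C1 on the base-stable (1R,7S,8R,10S)-8,11-dihydroxyguai-4-en-3-one F1. Propanoylation of the secondary alcohol as in step 6 gives the hydroxy propanoate F2, and acetylation as in step 7 rejoins the route at 22.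

3. Step 9, the dehydration. Regiocontrol of the elimination may leak to the endocyclic 9,10-position, chloride may substitute, or ionisation at C10 may lead to conjugation through C1. The fallback sets out from 19: acylation with methyl chlorooxoacetate (DMAP, pyridine, CH2Cl2) gives the tertiary methyl oxalate F3. Bu3SnH/AIBN in toluene at 110 °C (Barton–Dolan radical deoxygenation) then reduces the C10 radical from the open α-face. The route is rejoined at 21, bypassing 20.

**Further compounds**

F1 | step 11 | (1R,7S,8R,10S)-8,11-dihydroxyguai-4-en-3-one | O[C@@H]1C[C@H](C)[C@H]2CC(=O)C(C)=C2C[C@@H]1C(C)(C)O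
F2 | step 11 | (1R,7S,8R,10S)-11-hydroxy-8-propanoyloxyguai-4-en-3-one | CCC(=O)O[C@@H]1C[C@H](C)[C@H]2CC(=O)C(C)=C2C[C@@H]1C(C)(C)O
F3 | step 9 | (1R,7S,8R,10R)-11-acetoxy-10-(methoxyoxalyloxy)-8-propanoyloxyguai-4-en-3-one | CCC(=O)O[C@@H]1C[C@@](C)(OC(=O)C(=O)OC)[C@@H]2CC(=O)C(C)=C2C[C@@H]1C(C)(C)OC(C)=O
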